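## Analysis of the target

The target 27 is a C25 carboxylic acid on a trans-fused decalin; in the numbering used throughout, ring A is C1–C5 plus C10, ring B is C5–C10, C11–C15 is the arm on C9 (C15 = CO2H) and β is the face of the C10 methyl. Ring A is saturated, whereas ring B holds a tetrasubstituted C8=C9 double bond with a methyl on C8 and, on C9, a CH2CH2 link to an (E)-trisubstituted enoic acid. There are three contiguous stereocentres, all S: C4 (quaternary, methyl β, 4-methylpent-3-enyl α), C5 (H α) and C10 (quaternary, methyl β), so the two ring methyls are cis and 1,3-diaxial and the C5 hydrogen is trans to both. Three different alkenes are present (trisubstituted in the C4 chain, tetrasubstituted in ring B, conjugated E in the acid arm), which excludes late hydrogenation, strong acid and unselective electrophiles. The hard points are the two quaternary centres that flank C5, the distinction between the two carbon groups on C4, and the placement of the ring alkene and the E geometry without isomer mixtures. The plan rests on ring B: C9 lies between the methyl-bearing carbons C10 and C8, and C6 is para to it. This is the pattern of 2,6-dimethyl-1,4-benzoquinone, with C9 as its C1 carbonyl and C6 as its C4 carbonyl, and its C10=C5 bond can take up C1–C4 of ring A as a diene.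

## Retrosynthetic reasoning

Acid 27 is traced to ester 25, and 25 to terminal alkyne 23, by cutting C13–CH3 and C14–C15. Forward, a syn methylalumination gives alkenylalane 24, which is acylated. The cut is made here because syn carbometalation fixes the E geometry by mechanism, whereas olefination of a methyl ketone would give E/Z mixtures. Only the terminal alkyne reacts, so the two other alkenes are safe.

Alkyne 23 is the desilylated form of 22, which is cut at C9–C11 into enol triflate 19 and zinc reagent 21 (from bromide 20). Ketone 17 can enolise only toward C8 because C10 is quaternary, so triflate 19 fixes the C8=C9 position and the sp2–sp3 coupling keeps it. Addition to the hindered C9 carbonyl followed by dehydration would control neither.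

Ketone 17 is diketone 14 without its C2 carbonyl (through tosylhydrazone 15). The C2 oxygen is kept until this point because it is what makes C4 electrophilic.

In 14 the bond from C4 to the 4-methylpent-3-enyl chain is cut. Forward, Grignard reagent 12 (from bromide 11) adds under copper catalysis to the β carbon of enone 10. C4 already carries its methyl, so this one bond completes the quaternary centre, and the axial C10 methyl is to decide the face. The step needs a trans-fused enone with no other acidic site.

Enone 10 comes from silyl enol ether 9 by oxidation, and 9 is trans dione 6 without its C6 carbonyl (through hydrazone 7). C6 must be removed before the enone exists. With both present, C5–H would be α to one carbonyl and γ to the other, and an organocopper reagent would deprotonate it instead of adding.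

Trans dione 6 is the C5 epimer of cis dione 5, the reduction product of enedione 4. The C6 carbonyl is used once, for this epimerisation, and then deleted.

Adduct 4 is cut at C1–C10 and C4–C5 into diene 2 and quinone 3. This cut gives the most: one ring, two C–C bonds, the quaternary C10 in absolute form, all thirteen carbons of the decalin core with its three methyls, and an oxygen at each carbon that later needs one (C2, C6, C9). The forward reaction must be regioselective (C1 to C10) and face-selective at C10; C4 and C5 need not be right yet.

Diene 2 is the silyl dienol ether of enone 1.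

## Alternatives that were turned down

Alternative 1: The cuts are C9–C10 and C5–C6 on a preformed ring A. Forward, an enantioselective addition of an isopropenyl metal, catalysed by Cu(OTf)2 and a chiral phosphoramidite, to 3-methylcyclohex-2-enone A1 makes C10 quaternary, and the enolate is allylated at C5 anti to the new group, giving the trans ketone A2.
- For: A1 is very cheap, and C10 and C5 are set in one flask. The trans relation of the two new arms is the trans ring fusion itself. On this point the alternative is stronger than the chosen route, which must correct C5 by equilibration.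
- Against: no ring is formed. Ring B, the tetrasubstituted C8=C9 alkene and the C9 arm all remain to be built from an allyl and an isopropenyl group that do not supply the right carbon count for a direct closure. The C4 carbonyl carbon must receive two different carbon groups next to C5 with stereocontrol, which costs several steps of uncertain selectivity.
- Comparison: the chosen cycloaddition delivers both rings' carbons and a C9 ketone that can enolise in one direction only. It pays with three carbonyl groups to edit.

Alternative 2: The cuts are C3–C4 and C5–C10 in an acyclic trienone. Forward, the (E)-trisubstituted enone C4=C5 adds across the tethered diene in an intramolecular Diels–Alder reaction that closes both rings and gives the trans-fused octalinone A3.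
- For: this is the most convergent plan. Both quaternary centres and C5 arise at once, and the C4 configuration follows from the alkene geometry with the chain in place from the start. On C4 it is stronger than the chosen route, which depends on a facial preference.
- Against: the dienophile is β,β-disubstituted and the diene terminus C10 is fully substituted, so two quaternary centres must form in one thermal cycloaddition, for which close precedent is lacking. The endo/exo preference that decides cis or trans fusion is uncertain with a flexible ketone-bearing tether. Absolute control depends on a C9 silyloxy stereocentre that needs its own asymmetric synthesis. Afterwards the C1=C2 alkene must be reduced beside the chain alkene and C6 and C9 adjusted.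
- Comparison: the chosen key step is intermolecular, catalytic and precedented, and its precursors take one step. It offers reliability of the ring-forming event in place of convergence.

Alternative 3: The cut is the C8=C9 bond of ring B in a meso ring A triene. Forward, a chiral molybdenum imido alkylidene of the type Mo(NAr)(CHCMe2Ph)(diolate) selects one of two enantiotopic vinyl groups and closes ring B to give A4.
- For: symmetry sets the two quaternary centres together, with their methyls cis by construction. This is stronger than the chosen route at C4. The remaining vinyl group is a clean handle for the chain.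
- Against: the alkene formed has C9–H, whereas the target needs a carbon arm on C9, so a further C–C bond at an alkene carbon is required. The tertiary C5 silyl ether must become C5–H with trans stereochemistry, for which no reliable stereocontrolled reduction is evident. The metathesis joins a 1,1-disubstituted alkene to a vinyl group on a quaternary carbon and is expected to be slow. The meso precursor, with three contiguous fully substituted carbons, is itself long to make.
- Comparison: the chosen route has C9 as a carbonyl and C5 as C–H from the first ring-forming step.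

Key step: step 2

Remarks on the chemistry before the steps:
- Assumption: the sense of induction in step 2 is taken from the usual binding model for this catalyst class, which points to the (R)-prolinol-derived catalyst for the 10S adduct. If the first run gives the mirror image, the (S)-prolinol-derived catalyst is used and nothing else changes.
- C8 is a stereocentre only in intermediates 5–17. It is drawn 8α (equatorial, the epimer expected after equilibration) and becomes sp2 in step 11.

## Route

Step 1
Reactants: 1 (E)-pent-3-en-2-one
Product: 2 (E)-2-(tert-butyldimethylsilyloxy)penta-1,3-diene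
Conditions: TBSOTf, Et3N, Et2O, 0 °C; distillation
Reagents that add atoms: tert-butyldimethylsilyl trifluoromethanesulfonate, CC(C)(C)[Si](C)(C)OS(=O)(=O)C(F)(F)F
Why: Soft enolisation of a methyl enone: the silyl triflate activates the carbonyl and the amine removes a methyl proton, which gives the cross-conjugated 2-silyloxydiene and leaves the E alkene untouched.

Step 2
Reactants: 2 (E)-2-(tert-butyldimethylsilyloxy)penta-1,3-diene; 3 2,6-dimethyl-1,4-benzoquinone
Product: 4 (4aR,5R,8aS)-7-(tert-butyldimethylsilyloxy)-2,5,8a-trimethyl-4a,5,8,8a-tetrahydronaphthalene-1,4-dione (cis-fused adduct; 4α-methyl, 5β-H, 10β-methyl in the terpenoid numbering)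
Conditions: oxazaborolidinium triflimide from (R)-α,α-diphenylprolinol, tri(o-tolyl)boroxine and HNTf2 (20 mol %), 2 (1.2 equiv), CH2Cl2, −78 °C
Reagents that add atoms: none
Why: The proline-derived oxazaborolidinium ion binds the less hindered C6 carbonyl of 3 through the lone pair next to C5–H, which lowers the LUMO of the C10=C5 bond and makes C10 its electrophilic end; the closest known reaction type is the oxazaborolidinium-catalysed Diels–Alder reaction of 2,6-disubstituted benzoquinones with 2-silyloxydienes. Diene 2 adds in a concerted, asynchronous, suprafacial [4+2] cycloaddition in which its nucleophilic CH2 terminus (C1) leads at C10 and its methyl-bearing terminus (C4) follows at C5. Ring A closes by this cycloaddition as a six-membered silyl enol ether, with both new bonds formed on one face of the quinone. C10 is set by the catalyst, which covers one face of the bound double bond with an aryl group so that the diene arrives from the open face. C5 follows from suprafacial addition to the ring alkene (5-H cis to the 10-methyl), and C4 from the endo approach of the E diene. The step needs regioselectivity, face selectivity and mono-addition: the 2-silyloxy group (para) and the diene methyl (ortho) both direct to the same regioisomer relative to the activated C6 carbonyl, the two quinone double bonds are equivalent through the twofold axis, and adduct 4 is a weaker and more hindered dienophile than 3. C4 and C5 are reset later, so only the C10 configuration has to persist.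

Step 3
Reactants: 4 cis-fused enedione adduct
Product: 5 cis-fused 2-(tert-butyldimethylsilyloxy)-4α,8,10β-trimethyl-5β-H-decal-2-ene-6,9-dione (C8 epimers)
Conditions: Zn dust, AcOH (5 equiv), CH2Cl2, 0 °C
Reagents that add atoms: none
Why: Dissolving-metal reduction of an enedione: zinc transfers two electrons to the C6/C9 enedione and the bis-enolate is protonated at C7 and C8. The hindered TBS enol ether and the ring fusion should survive the short, anhydrous exposure, and the C8 mixture converges in step 4.

Step 4
Reactants: 5 cis-fused dione
Product: 6 trans-fused 2-(tert-butyldimethylsilyloxy)-4α,8α,10β-trimethyl-5α-H-decal-2-ene-6,9-dione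
Conditions: DBU (0.2 equiv), PhMe, 25–40 °C; cis isomer separated and resubmitted
Reagents that add atoms: none
Why: Thermodynamic epimerisation through the C5–C6 enolate: in the trans isomer C1 and C4 are both equatorial on ring B and C6 is equatorial on ring A, whereas the cis form must place C6 axial. C8 equilibrates at the same time to the equatorial methyl, and the aprotic amine base leaves the silyl enol ether intact.

Step 5
Reactants: 6 trans-fused dione
Product: 7 C6 p-toluenesulfonylhydrazone of 6
Conditions: TsNHNH2 (1.05 equiv), MgSO4, THF, 40 °C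
Reagents that add atoms: p-toluenesulfonohydrazide, Cc1ccc(cc1)S(=O)(=O)NN
Why: Hydrazone condensation at the only accessible ketone: C9 lies between the quaternary C10 and the branched C8 and should not react, and the neutral conditions spare the silyl enol ether.

Step 6
Reactants: 7 C6 tosylhydrazone
Product: 9 trans-fused 2-(tert-butyldimethylsilyloxy)-4α,8α,10β-trimethyl-5α-H-decal-2-en-9-one, via N-boryl sulfonohydrazide 8 (not isolated)
Conditions: catecholborane (1.5 equiv), CHCl3, 0 °C; then NaOAc·3H2O, reflux
Reagents that add atoms: none
Why: Tosylhydrazone reduction to a methylene group: hydride adds to C=N, acetate triggers loss of sulfinate, and the diazene loses N2. The conditions are neutral, so the silyl enol ether, the C9 ketone and the C5 configuration stay as they are. C6 is removed here because a C6 ketone would make C5–H doubly activated once the enone exists.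

Step 7
Reactants: 9 C6-deoxygenated silyl enol ether
Product: 10 trans-fused 4,8α,10β-trimethyl-5α-H-decal-3-ene-2,9-dione
Conditions: Pd(OAc)2 (1.1 equiv), MeCN, 40 °C
Reagents that add atoms: none
Why: Saegusa–Ito oxidation: divalent palladium attacks C3 of the enol ether and β-hydride elimination of C4–H gives the C3=C4 enone. The regiochemistry is fixed by the enol ether (and C10, being quaternary, allows no other enone), and the C4 stereocentre is erased on purpose.

Step 8
Reactants: 10 trans-fused enone; 11 5-bromo-2-methylpent-2-ene
Product: 14 4β,8α,10β-trimethyl-4α-(4-methylpent-3-enyl)-5α-H-decalin-2,9-dione, via Grignard reagent 12 (not isolated), via trimethylsilyl enol ether 13 (not isolated)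
Conditions: 11, Mg, THF; then 10, CuBr·SMe2 (10 mol %), TMSCl, DMPU, THF, −78 → −30 °C; then 1 M HCl
Reagents that add atoms: none
Why: Copper-catalysed conjugate addition of a Grignard reagent to a β,β-disubstituted enone, accelerated by TMSCl, which traps the enolate as 13. The axial C10 methyl lies 1,3-syn over the β face of C4, so the organocopper species is expected to enter from the α face, placing the chain α (equatorial) and leaving the C4 methyl β, cis to the C10 methyl. The C9 ketone is too hindered for 1,2-addition at this temperature.

Step 9
Reactants: 14 2,9-diketone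
Product: 15 C2 p-toluenesulfonylhydrazone of 14
Conditions: TsNHNH2 (1.05 equiv), EtOH, 50 °C
Reagents that add atoms: p-toluenesulfonohydrazide, Cc1ccc(cc1)S(=O)(=O)NN
Why: Selective hydrazone condensation: C2 is flanked by two CH2 groups and reacts, while C9 (quaternary C10 on one side, branched C8 on the other) should not.

Step 10
Reactants: 15 C2 tosylhydrazone
Product: 17 4β,8α,10β-trimethyl-4α-(4-methylpent-3-enyl)-5α-H-decalin-9-one, via N-boryl sulfonohydrazide 16 (not isolated)
Conditions: catecholborane (1.5 equiv), CHCl3, 0 °C → rt; then NaOAc·3H2O, reflux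
Reagents that add atoms: none
Why: Same tosylhydrazone reduction as in step 6. Catecholborane does not hydroborate the trisubstituted alkene at this temperature, and the quaternary C4 next to C3 cannot be affected.

Step 11
Reactants: 17 C9 ketone
Product: 19 4β,8,10β-trimethyl-4α-(4-methylpent-3-enyl)-5α-H-decal-8-en-9-yl trifluoromethanesulfonate, via potassium enolate 18 (not isolated)
Conditions: KN(SiMe3)2, THF, −78 → 0 °C; then PhNTf2, −78 °C → rt
Reagents that add atoms: N-phenylbis(trifluoromethanesulfonimide), O=S(=O)(N(c1ccccc1)S(=O)(=O)C(F)(F)F)C(F)(F)F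
Why: Enol triflate formation: the ketone has a single α hydrogen (C8–H, since C10 is quaternary), so only the C8=C9 enolate can form and O-sulfonylation fixes the tetrasubstituted alkene. The C8 stereocentre disappears.

Step 12
Reactants: 19 enol triflate; 20 (4-bromobut-1-yn-1-yl)trimethylsilane
Product: 22 9-[4-(trimethylsilyl)but-3-ynyl]-4β,8,10β-trimethyl-4α-(4-methylpent-3-enyl)-5α-H-decal-8-ene, via alkylzinc bromide 21 (not isolated)
Conditions: 20, Zn dust, LiCl, THF, 50 °C; then 19, Pd(OAc)2 (5 mol %), SPhos (10 mol %), THF, 60 °C
Reagents that add atoms: none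
Why: Negishi sp2–sp3 coupling: zerovalent palladium formed in situ inserts into the C9–OTf bond, the primary alkylzinc transmetalates, and the bulky biarylphosphine favours reductive elimination over β-hydride elimination. The alkene position is retained.

Step 13
Reactants: 22 silyl alkyne
Product: 23 9-(but-3-ynyl)-4β,8,10β-trimethyl-4α-(4-methylpent-3-enyl)-5α-H-decal-8-ene
Conditions: K2CO3 (cat.), MeOH, rt
Reagents that add atoms: none
Why: Methanolysis of the C(sp)–Si bond; nothing else in this hydrocarbon can react.

Step 14
Reactants: 23 terminal alkyne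
Product: 25 ethyl ester of 27, via alkenyl dimethylalane 24 (not isolated)
Conditions: Me3Al (3 equiv), Cp2ZrCl2 (25 mol %), CH2Cl2, 0 °C → rt; then ClCO2Et, rt
Reagents that add atoms: trimethylaluminium, C[Al](C)C; ethyl chloroformate, CCOC(=O)Cl
Why: Zirconium-catalysed methylalumination: methyl and aluminium add syn across the terminal alkyne with aluminium on the terminal carbon, and the alkenylalane is acylated by the chloroformate with retention, which gives the E enoate. Tri- and tetrasubstituted alkenes do not react.

Step 15
Reactants: 25 ethyl ester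
Product: 27 (2E)-3-methyl-5-[(4aS,5S,8aS)-2,5,8a-trimethyl-5-(4-methylpent-3-en-1-yl)-3,4,4a,5,6,7,8,8a-octahydronaphthalen-1-yl]pent-2-enoic acid, via lithium carboxylate 26 (not isolated)
Conditions: LiOH, THF/MeOH/H2O, 50 °C; then 1 M HCl, 0 °C
Reagents that add atoms: lithium hydroxide, [Li+].[OH-]
Why: Saponification of the conjugated ester; the alkene geometry and the ring alkene are stable to aqueous base and to brief cold acidification.

## Compound list

1 | (E)-pent-3-en-2-one | C/C=C/C(C)=O | starting material
2 | (E)-2-(tert-butyldimethylsilyloxy)penta-1,3-diene | C=C(O[Si](C)(C)C(C)(C)C)/C=C/C | intermediate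
3 | 2,6-dimethyl-1,4-benzoquinone | CC1=CC(=O)C=C(C)C1=O | starting material
4 | (4aR,5R,8aS)-7-(tert-butyldimethylsilyloxy)-2,5,8a-trimethyl-4a,5,8,8a-tetrahydronaphthalene-1,4-dione | C[C@@H]1C=C(O[Si](C)(C)C(C)(C)C)C[C@]2(C)C(=O)C(C)=CC(=O)[C@H]12 | intermediate
5 | cis-fused 2-(tert-butyldimethylsilyloxy)-4α,8,10β-trimethyl-5β-H-decal-2-ene-6,9-dione (C8 epimers) | C[C@@H]1C=C(O[Si](C)(C)C(C)(C)C)C[C@]2(C)C(=O)C(C)CC(=O)[C@H]12 | intermediate
6 | trans-fused 2-(tert-butyldimethylsilyloxy)-4α,8α,10β-trimethyl-5α-H-decal-2-ene-6,9-dione | C[C@@H]1C=C(O[Si](C)(C)C(C)(C)C)C[C@]2(C)C(=O)[C@H](C)CC(=O)[C@@H]12 | intermediate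
7 | C6 p-toluenesulfonylhydrazone of 6 | C[C@@H]1C=C(O[Si](C)(C)C(C)(C)C)C[C@]2(C)C(=O)[C@H](C)CC(=NNS(=O)(=O)c3ccc(C)cc3)[C@@H]12 | intermediate
8 | N-(1,3,2-benzodioxaborol-2-yl) C6 sulfonohydrazide from 7 | C[C@@H]1C=C(O[Si](C)(C)C(C)(C)C)C[C@]2(C)C(=O)[C@H](C)CC(N(NS(=O)(=O)c3ccc(C)cc3)B3Oc4ccccc4O3)[C@@H]12 | intermediate (not isolated)
9 | trans-fused 2-(tert-butyldimethylsilyloxy)-4α,8α,10β-trimethyl-5α-H-decal-2-en-9-one | C[C@@H]1C=C(O[Si](C)(C)C(C)(C)C)C[C@]2(C)C(=O)[C@H](C)CC[C@@H]12 | intermediate
10 | trans-fused 4,8α,10β-trimethyl-5α-H-decal-3-ene-2,9-dione | CC1=CC(=O)C[C@]2(C)C(=O)[C@H](C)CC[C@@H]12 | intermediate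
11 | 5-bromo-2-methylpent-2-ene | CC(C)=CCCBr | starting material
12 | (4-methylpent-3-en-1-yl)magnesium bromide | CC(C)=CCC[Mg]Br | intermediate (not isolated)
13 | 2-(trimethylsilyloxy)-4β,8α,10β-trimethyl-4α-(4-methylpent-3-enyl)-5α-H-decal-2-en-9-one | CC(C)=CCC[C@]1(C)C=C(O[Si](C)(C)C)C[C@]2(C)C(=O)[C@H](C)CC[C@@H]12 | intermediate (not isolated)
14 | 4β,8α,10β-trimethyl-4α-(4-methylpent-3-enyl)-5α-H-decalin-2,9-dione | CC(C)=CCC[C@]1(C)CC(=O)C[C@]2(C)C(=O)[C@H](C)CC[C@@H]12 | intermediate
15 | C2 p-toluenesulfonylhydrazone of 14 | CC(C)=CCC[C@]1(C)CC(=NNS(=O)(=O)c3ccc(C)cc3)C[C@]2(C)C(=O)[C@H](C)CC[C@@H]12 | intermediate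
16 | N-(1,3,2-benzodioxaborol-2-yl) C2 sulfonohydrazide from 15 | CC(C)=CCC[C@]1(C)CC(N(NS(=O)(=O)c3ccc(C)cc3)B3Oc4ccccc4O3)C[C@]2(C)C(=O)[C@H](C)CC[C@@H]12 | intermediate (not isolated)
17 | 4β,8α,10β-trimethyl-4α-(4-methylpent-3-enyl)-5α-H-decalin-9-one | CC(C)=CCC[C@]1(C)CCC[C@]2(C)C(=O)[C@H](C)CC[C@@H]12 | intermediate
18 | potassium C8=C9 enolate of 17 | CC(C)=CCC[C@]1(C)CCC[C@]2(C)C([O-])=C(C)CC[C@@H]12.[K+] | intermediate (not isolated)
19 | 4β,8,10β-trimethyl-4α-(4-methylpent-3-enyl)-5α-H-decal-8-en-9-yl trifluoromethanesulfonate | CC(C)=CCC[C@]1(C)CCC[C@]2(C)C(OS(=O)(=O)C(F)(F)F)=C(C)CC[C@@H]12 | intermediate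
20 | (4-bromobut-1-yn-1-yl)trimethylsilane | C[Si](C)(C)C#CCCBr | starting material
21 | [4-(trimethylsilyl)but-3-yn-1-yl]zinc bromide | C[Si](C)(C)C#CCC[Zn]Br | intermediate (not isolated)
22 | 9-[4-(trimethylsilyl)but-3-ynyl]-4β,8,10β-trimethyl-4α-(4-methylpent-3-enyl)-5α-H-decal-8-ene | CC(C)=CCC[C@]1(C)CCC[C@]2(C)C(CCC#C[Si](C)(C)C)=C(C)CC[C@@H]12 | intermediate
23 | 9-(but-3-ynyl)-4β,8,10β-trimethyl-4α-(4-methylpent-3-enyl)-5α-H-decal-8-ene | CC(C)=CCC[C@]1(C)CCC[C@]2(C)C(CCC#C)=C(C)CC[C@@H]12 | intermediate
24 | (E)-alkenyl dimethylalane from 23 (Al on C14, methyl on C13) | CC(C)=CCC[C@]1(C)CCC[C@]2(C)C(CC/C(C)=C/[Al](C)C)=C(C)CC[C@@H]12 | intermediate (not isolated)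
25 | ethyl (2E)-3-methyl-5-[(4aS,5S,8aS)-2,5,8a-trimethyl-5-(4-methylpent-3-en-1-yl)-3,4,4a,5,6,7,8,8a-octahydronaphthalen-1-yl]pent-2-enoate | CC(C)=CCC[C@]1(C)CCC[C@]2(C)C(CC/C(C)=C/C(=O)OCC)=C(C)CC[C@@H]12 | intermediate
26 | lithium carboxylate of 27 | CC(C)=CCC[C@]1(C)CCC[C@]2(C)C(CC/C(C)=C/C(=O)[O-])=C(C)CC[C@@H]12.[Li+] | intermediate (not isolated)
27 | (2E)-3-methyl-5-[(4aS,5S,8aS)-2,5,8a-trimethyl-5-(4-methylpent-3-en-1-yl)-3,4,4a,5,6,7,8,8a-octahydronaphthalen-1-yl]pent-2-enoic acid | CC(C)=CCC[C@]1(C)CCC[C@]2(C)C(CC/C(C)=C/C(=O)O)=C(C)CC[C@@H]12 | target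

## Step count and least certain steps

Total: 15 steps. Longest linear sequence: 15 steps (1 → 27); 3, 11 and 20 enter as purchased materials.

**Step 2 (key step).**
- Risk: loss of enantioselectivity through an uncatalysed or proton-catalysed background cycloaddition, protodesilylation of the diene by the strong acid, or a stepwise conjugate addition that does not close the ring.
- Fallback: from 2 and 3, the cycloaddition is promoted by an achiral Lewis acid (BF3·OEt2, CH2Cl2, −78 °C), which binds the same C6 carbonyl and should keep the regiochemistry. This gives the racemate, that is 4 together with its mirror image, the ent-adduct F1. The enantiomers are separated by preparative chromatography on a chiral stationary phase, and the route is rejoined at 4.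

**Step 4.**
- Risk: an equilibrium that does not lie far enough on the trans side. The angular methyl is axial in the trans isomer, and with C2/C3 sp2 the cis isomer loses most of its usual penalty, so the energy gap is expected to be small and several recycles may be needed.
- Fallback: it sets out from 5 and moves the equilibration to a saturated ring A, where the cis form pays an extra 1,3-diaxial contact between C6 and the axial C3–H. Aqueous HCl in THF cleaves the enol ether to the cis-fused 2,6,9-trione F2 and equilibrates it by acid-catalysed enolisation to the trans-fused 2,6,9-trione F3. Ethylene glycol with PPTS in benzene protects the least hindered ketone as the C2 dioxolane F4. TsNHNH2 gives the C6 tosylhydrazone F5, catecholborane gives the N-boryl sulfonohydrazide F6, and NaOAc·3H2O at reflux gives the C6-deoxygenated ketal F7. Aqueous acid in acetone frees the 2,9-dione F8. Dehydrogenation with 2-iodoxybenzoic acid (DMSO/PhMe, 70 °C) at the C2 ketone can only lead to the C3=C4 enone, because C1 has no β hydrogen, and the hindered C9 ketone is expected to enolise far more slowly, so the route is rejoined at 10.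

**Step 8.**
- Risk: poor or reversed facial selectivity. The stereoelectronically preferred axial entry is syn to the C10 methyl and competes with the sterically open α face. The addition to this hindered enone may also be slow.
- Fallback: it sets out from 3 and interchanges the order in which the two C4 groups arrive, so that a β (axial) preference becomes the useful one. Wittig reaction of purchased 5-methylhex-4-enal with 1-(triphenylphosphoranylidene)propan-2-one gives (E)-8-methylnona-3,7-dien-2-one F9, and silylation as in step 1 gives the diene F10. Cycloaddition with 3 as in step 2 gives the cis-fused adduct F11. The operations of steps 3–7 then give in turn the cis dione F12, the trans dione F13, the C6 tosylhydrazone F14, the N-boryl sulfonohydrazide F15, the C6-deoxygenated silyl enol ether F16 and the 4-(4-methylpent-3-enyl) enone F17. Copper-catalysed addition of MeMgBr with TMSCl (CuBr·SMe2, THF, −78 °C) then delivers the methyl group, and the route is rejoined at 13.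

**Step 12.**
- Risk: slow oxidative addition into the hindered tetrasubstituted triflate, with reduction of the triflate or homocoupling of the zinc reagent taking over.
- Fallback: it sets out from 19 and builds the arm one carbon at a time. Carbonylation (Pd(OAc)2, dppp, CO, MeOH, Et3N, DMF, 70 °C) gives the C9 methyl ester F18, i-Bu2AlH gives the allylic alcohol F19, and PBr3 with pyridine gives the allylic bromide F20. Alkylation with 3-(trimethylsilyl)prop-2-ynyllithium F21 (from 1-(trimethylsilyl)propyne, n-BuLi, TMEDA, THF, −78 °C) rejoins the route at 22.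

## Further compounds

F1 | step 2 | (4aS,5S,8aR)-7-(tert-butyldimethylsilyloxy)-2,5,8a-trimethyl-4a,5,8,8a-tetrahydronaphthalene-1,4-dione (enantiomer of 4) | C[C@H]1C=C(O[Si](C)(C)C(C)(C)C)C[C@@]2(C)C(=O)C(C)=CC(=O)[C@@H]12
F2 | step 4 | cis-fused 4α,8,10β-trimethyl-5β-H-decalin-2,6,9-trione (C8 epimers) | C[C@@H]1CC(=O)C[C@]2(C)C(=O)C(C)CC(=O)[C@H]12
F3 | step 4 | trans-fused 4α,8α,10β-trimethyl-5α-H-decalin-2,6,9-trione | C[C@@H]1CC(=O)C[C@]2(C)C(=O)[C@H](C)CC(=O)[C@@H]12
F4 | step 4 | 2,2-ethylenedioxy-4α,8α,10β-trimethyl-5α-H-decalin-6,9-dione | C[C@@H]1CC3(OCCO3)C[C@]2(C)C(=O)[C@H](C)CC(=O)[C@@H]12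
F5 | step 4 | C6 p-toluenesulfonylhydrazone of F4 | C[C@@H]1CC3(OCCO3)C[C@]2(C)C(=O)[C@H](C)CC(=NNS(=O)(=O)c4ccc(C)cc4)[C@@H]12
F6 | step 4 | N-(1,3,2-benzodioxaborol-2-yl) C6 sulfonohydrazide from F5 | C[C@@H]1CC3(OCCO3)C[C@]2(C)C(=O)[C@H](C)CC(N(NS(=O)(=O)c4ccc(C)cc4)B4Oc5ccccc5O4)[C@@H]12
F7 | step 4 | 2,2-ethylenedioxy-4α,8α,10β-trimethyl-5α-H-decalin-9-one | C[C@@H]1CC3(OCCO3)C[C@]2(C)C(=O)[C@H](C)CC[C@@H]12
F8 | step 4 | trans-fused 4α,8α,10β-trimethyl-5α-H-decalin-2,9-dione | C[C@@H]1CC(=O)C[C@]2(C)C(=O)[C@H](C)CC[C@@H]12
F9 | step 8 | (E)-8-methylnona-3,7-dien-2-one | CC(=O)/C=C/CCC=C(C)C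
F10 | step 8 | (E)-2-(tert-butyldimethylsilyloxy)-8-methylnona-1,3,7-triene | C=C(O[Si](C)(C)C(C)(C)C)/C=C/CCC=C(C)C
F11 | step 8 | cis-fused adduct with 4α-(4-methylpent-3-enyl), 5β-H, 10β-methyl (analogue of 4) | CC(C)=CCC[C@@H]1C=C(O[Si](C)(C)C(C)(C)C)C[C@]2(C)C(=O)C(C)=CC(=O)[C@H]12
F12 | step 8 | cis-fused dione, analogue of 5 with 4α-(4-methylpent-3-enyl) (C8 epimers) | CC(C)=CCC[C@@H]1C=C(O[Si](C)(C)C(C)(C)C)C[C@]2(C)C(=O)C(C)CC(=O)[C@H]12
F13 | step 8 | trans-fused dione, analogue of 6 with 4α-(4-methylpent-3-enyl) | CC(C)=CCC[C@@H]1C=C(O[Si](C)(C)C(C)(C)C)C[C@]2(C)C(=O)[C@H](C)CC(=O)[C@@H]12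
F14 | step 8 | C6 p-toluenesulfonylhydrazone of F13 | CC(C)=CCC[C@@H]1C=C(O[Si](C)(C)C(C)(C)C)C[C@]2(C)C(=O)[C@H](C)CC(=NNS(=O)(=O)c3ccc(C)cc3)[C@@H]12
F15 | step 8 | N-(1,3,2-benzodioxaborol-2-yl) C6 sulfonohydrazide from F14 | CC(C)=CCC[C@@H]1C=C(O[Si](C)(C)C(C)(C)C)C[C@]2(C)C(=O)[C@H](C)CC(N(NS(=O)(=O)c3ccc(C)cc3)B3Oc4ccccc4O3)[C@@H]12
F16 | step 8 | C6-deoxygenated silyl enol ether, analogue of 9 with 4α-(4-methylpent-3-enyl) | CC(C)=CCC[C@@H]1C=C(O[Si](C)(C)C(C)(C)C)C[C@]2(C)C(=O)[C@H](C)CC[C@@H]12
F17 | step 8 | trans-fused 8α,10β-dimethyl-4-(4-methylpent-3-enyl)-5α-H-decal-3-ene-2,9-dione | CC(C)=CCCC1=CC(=O)C[C@]2(C)C(=O)[C@H](C)CC[C@@H]12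
F18 | step 12 | methyl 4β,8,10β-trimethyl-4α-(4-methylpent-3-enyl)-5α-H-decal-8-ene-9-carboxylate | CC(C)=CCC[C@]1(C)CCC[C@]2(C)C(C(=O)OC)=C(C)CC[C@@H]12
F19 | step 12 | [4β,8,10β-trimethyl-4α-(4-methylpent-3-enyl)-5α-H-decal-8-en-9-yl]methanol | CC(C)=CCC[C@]1(C)CCC[C@]2(C)C(CO)=C(C)CC[C@@H]12
F20 | step 12 | 9-(bromomethyl)-4β,8,10β-trimethyl-4α-(4-methylpent-3-enyl)-5α-H-decal-8-ene | CC(C)=CCC[C@]1(C)CCC[C@]2(C)C(CBr)=C(C)CC[C@@H]12
F21 | step 12 | 3-(trimethylsilyl)prop-2-ynyllithium | [Li]CC#C[Si](C)(C)C
A1 | alternative 1 | 3-methylcyclohex-2-enone | CC1=CC(=O)CCC1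
A2 | alternative 1 | trans-2-allyl-3-methyl-3-(prop-1-en-2-yl)cyclohexanone | O=C1CCC[C@](C)(C(C)=C)[C@H]1CC=C
A3 | alternative 2 | trans-fused 6-oxo-9-(tert-butyldimethylsilyloxy) octalin with C4 and C10 quaternary centres and a C1=C2 alkene | CC(C)=CCC[C@]1(C)CC=C[C@]2(C)[C@@H](O[Si](C)(C)C(C)(C)C)CCC(=O)[C@@H]12
A4 | alternative 3 | bicyclic C8=C9 alkene with C8 methyl, C4 vinyl and C5 trimethylsilyloxy group | C=C[C@]1(C)CCC[C@]2(C)C=C(C)CC[C@@]12O[Si](C)(C)C
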